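**Retrosynthetic overview**

1. The ring is numbered C1 (Me, Cl), C2, C3 (Me, Br), C4 (E-chlorovinyl), C5, C6 (Br). The strategy rests on the unit C6 (carbonyl level)–C5H2–C4(H)(vinyl) of the single six-membered ring, which is the product pattern of an enol ether radical cation trapped by an allylsilane.
2. C3–Br comes from a C3–OMe group by ionization in the last step. The cis C1–Cl/C6–Br pair comes from a C1=C6 alkene by epoxidation, chloride opening at C1 and inversion at C6.
3. The C1=C6 alkene comes from a C6 ketone by formyl-directed methylation at C1, reduction and anti elimination. The chlorovinyl group comes from the vinyl group by cross-metathesis with (E)-1,2-dichloroethene.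
4. The only ring is closed by anodic coupling of an acyclic 2-methoxyalkene with an allylsilane, forming C4–C5; C4 is set from C3.
5. The acyclic precursor comes from (S)-linalool, which supplies C3, by O-methylation, ozonolysis, esterification, cross-metathesis with allyltrimethylsilane and ester methylenation.

Key step: step 6

Remark: (S)-(+)-linalool is assumed to be available in high enantiomeric purity, because its carbinol carbon (C3) is the only source of absolute configuration; the ring numbering above is used throughout.

**Route**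

Step 1
Reactants: 1 (S)-(+)-linalool
Product: 2 (S)-3-methoxy-3,7-dimethylocta-1,6-diene
Conditions: NaH, MeI, THF/DMF, 0 °C to rt
Reagents that add atoms: iodomethane, CI
Why: Williamson ether synthesis on the tertiary alkoxide; no bond to the stereocentre is broken, so C3 keeps the S configuration.

Step 2
Reactants: 2 (S)-3-methoxy-3,7-dimethylocta-1,6-diene
Product: 4 (S)-4-methoxy-4-methylhex-5-enal, via ozonide 3 (not isolated)
Conditions: O3, CH2Cl2, −78 °C, Sudan Red 7B end-point; then Me2S, −78 °C to rt
Reagents that add atoms: ozone, [O-][O+]=O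
Why: Criegee ozonolysis should be chemoselective for the electron-rich trisubstituted alkene over the vinyl group, which is monosubstituted and deactivated by the allylic oxygen, and dimethyl sulfide reduces the ozonide to the aldehyde.

Step 3
Reactants: 4 (S)-4-methoxy-4-methylhex-5-enal
Product: 5 methyl (S)-4-methoxy-4-methylhex-5-enoate
Conditions: I2, KOH, MeOH, 0 °C
Reagents that add atoms: methanol, CO
Why: Oxidative esterification of the aldehyde by hypoiodite in methanol; the isolated vinyl group and the tertiary ether should be inert and no stereocentre is enolizable.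

Step 4
Reactants: 5 methyl (S)-4-methoxy-4-methylhex-5-enoate; 6 allyltrimethylsilane
Product: 7 methyl (S,E)-4-methoxy-4-methyl-7-(trimethylsilyl)hept-5-enoate
Conditions: second-generation Hoveyda–Grubbs catalyst (5 mol %), 6 (4 equiv), CH2Cl2, 40 °C; chromatography on Et3N-treated silica
Reagents that add atoms: allyltrimethylsilane (6), C=CC[Si](C)(C)C
Why: Olefin cross-metathesis between the unhindered allylsilane and a vinyl group on a fully substituted allylic carbon, which should not homodimerize; the bulk at C3 favours the E-alkene, and neutral handling avoids acid-induced 1,4-elimination of the 4-alkoxy allylsilane.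

Step 5
Reactants: 7 methyl (S,E)-4-methoxy-4-methyl-7-(trimethylsilyl)hept-5-enoate
Product: 8 (S,E)-(4,7-dimethoxy-4-methylocta-2,7-dien-1-yl)trimethylsilane
Conditions: Cp2TiMe2 (2.5 equiv), toluene, 65 °C, dark; filtration through basic alumina
Reagents that add atoms: dimethyltitanocene, [CH3-].[CH3-].[Ti+4].c1cc[cH-]c1.c1cc[cH-]c1
Why: Petasis methylenation converts the ester carbonyl into the 2-methoxy-1-alkene without enolization, so the enol ether is formed only at C5=C6; the allylsilane and the ether should be inert.

Step 6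
Reactants: 8 (S,E)-(4,7-dimethoxy-4-methylocta-2,7-dien-1-yl)trimethylsilane
Product: 9 (3S,4S)-1,1,4-trimethoxy-4-methyl-3-vinylcyclohexane
Conditions: reticulated vitreous carbon anode, Pt cathode, undivided cell, constant current 8 mA (2.2 F/mol), 0.1 M LiClO4, MeOH/CH2Cl2 1:4, 2,6-lutidine, rt
Reagents that add atoms: methanol, CO
Why: One-electron oxidation of the enol ether C5=C6 gives a radical cation whose terminal carbon C5 is attacked by C4 of the allylsilane; the β-silyl cation loses the silyl group to methanol and leaves the C4 vinyl group, and the C6 α-methoxy radical is oxidized and captured by methanol as the dimethyl ketal. The closest known reaction type is the intramolecular anodic olefin coupling of enol ether radical cations with allylsilanes, an umpolung that joins two nucleophilic carbons. The only ring (six-membered, C1–C6) closes exo at the allylsilane alkene (C4 inside the ring, its alkene partner outside), with both enol ether carbons C5 and C6 inside the ring, which is the less usual topology for this coupling. The new stereocentre C4 is set from C3 in a chair-like transition state with the C3 methyl and the alkenylsilane equatorial and the C3 methoxy axial, in the inside position of the attacked alkene, so that OMe and vinyl end up cis (3S,4S). The step needs ring closure to outrun methanol capture of the radical cation and needs a neutral medium; the six-membered chair, the low methanol content and the 2,6-lutidine buffer should secure this. Any C4 epimer is separated here, so that the absolute configuration of C4 rests on C3 alone.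

Step 7
Reactants: 9 (3S,4S)-1,1,4-trimethoxy-4-methyl-3-vinylcyclohexane; 10 (E)-1,2-dichloroethene
Product: 11 (3S,4S)-3-[(E)-2-chlorovinyl]-1,1,4-trimethoxy-4-methylcyclohexane
Conditions: Mo(=NC6F5)(=CHCMe2Ph)(2,5-Me2C4H2N)(OAr), Ar = 2,6-bis(2,4,6-triisopropylphenyl)phenyl (5 mol %), 10 (8 equiv), benzene, 22 °C
Reagents that add atoms: (E)-1,2-dichloroethene (10), Cl/C=C/Cl
Why: Stereoretentive (kinetically E-selective) molybdenum-catalysed cross-metathesis of a terminal α-branched alkene with (E)-1,2-dichloroethene should give the E-alkenyl chloride; the substrate carries only ether and ketal groups, which the alkylidene tolerates.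

Step 8
Reactants: 11 (3S,4S)-3-[(E)-2-chlorovinyl]-1,1,4-trimethoxy-4-methylcyclohexane
Product: 12 (3S,4S)-3-[(E)-2-chlorovinyl]-4-methoxy-4-methylcyclohexan-1-one
Conditions: PPTS, acetone/H2O 10:1, rt
Reagents that add atoms: water, O
Why: Acid-catalysed ketal hydrolysis; the tertiary methyl ether and the alkenyl chloride are stable to pyridinium tosylate, and neither stereocentre is α to the new ketone.

Step 9
Reactants: 12 (3S,4S)-3-[(E)-2-chlorovinyl]-4-methoxy-4-methylcyclohexan-1-one
Product: 13 (4S,5S)-5-[(E)-2-chlorovinyl]-2-(hydroxymethylidene)-4-methoxy-4-methylcyclohexan-1-one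
Conditions: NaH, HCO2Et, EtOH (cat.), THF, 0 °C to rt; aq. HCl work-up
Reagents that add atoms: ethyl formate, CCOC=O
Why: Claisen formylation under equilibrating conditions should go to the less hindered α-methylene C1, because a planar hydroxymethylidene at C5 would clash with the C4 chlorovinyl group; this fixes a regiochemistry that direct kinetic enolate methylation of a 3-substituted cyclohexanone would not secure.

Step 10
Reactants: 13 (4S,5S)-5-[(E)-2-chlorovinyl]-2-(hydroxymethylidene)-4-methoxy-4-methylcyclohexan-1-one
Product: 15 (2S,4S,5S)-5-[(E)-2-chlorovinyl]-4-methoxy-2,4-dimethylcyclohexan-1-one, via formyl methyl ketone 14 (not isolated)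
Conditions: K2CO3, MeI, acetone, reflux; then 2% aq. NaOH, MeOH, rt
Reagents that add atoms: iodomethane, CI
Why: C-Alkylation of the 1,3-dicarbonyl anion puts the methyl on C1 only, and hydroxide then removes the formyl group by retro-Claisen cleavage; C1 equilibrates through the enolate to the equatorial methyl epimer (2S).

Step 11
Reactants: 15 (2S,4S,5S)-5-[(E)-2-chlorovinyl]-4-methoxy-2,4-dimethylcyclohexan-1-one
Product: 16 (1R,2S,4S,5S)-5-[(E)-2-chlorovinyl]-4-methoxy-2,4-dimethylcyclohexan-1-ol
Conditions: LiBH(s-Bu)3 (L-Selectride), THF, −78 °C; then H2O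
Reagents that add atoms: none
Why: Bulky trialkylborohydride reduction: hydride should enter C6 from the equatorial direction and give the axial alcohol (1R) cis to the C1 methyl, which places C1–H anti to the hydroxyl for the next step.

Step 12
Reactants: 16 (1R,2S,4S,5S)-5-[(E)-2-chlorovinyl]-4-methoxy-2,4-dimethylcyclohexan-1-ol
Product: 18 (4S,5S)-4-[(E)-2-chlorovinyl]-5-methoxy-1,5-dimethylcyclohex-1-ene, via dichlorophosphate ester 17 (not isolated)
Conditions: POCl3, pyridine, 0 °C to 60 °C
Reagents that add atoms: none
Why: E2 dehydration of the axial dichlorophosphate: the axial tertiary C1–H is anti-periplanar and its loss gives the more substituted (Zaitsev) C1=C6 alkene; the C5=C6 isomer is the expected minor product and is separated on AgNO3-impregnated silica.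

Step 13
Reactants: 18 (4S,5S)-4-[(E)-2-chlorovinyl]-5-methoxy-1,5-dimethylcyclohex-1-ene
Product: 19 (1S,3S,4S,6R)-4-[(E)-2-chlorovinyl]-3-methoxy-1,3-dimethyl-7-oxabicyclo[4.1.0]heptane
Conditions: mCPBA, NaHCO3, CH2Cl2, 0 °C
Reagents that add atoms: 3-chloroperoxybenzoic acid, OOC(=O)c1cccc(Cl)c1
Why: Prilezhaev epoxidation: the peracid should react with the electron-rich trisubstituted C1=C6 alkene and not with the chloroalkene, and approach anti to the pseudoaxial C3 methoxy group that covers the other face at C1, which sets C1 and C6 (1S,6R).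

Step 14
Reactants: 19 (1S,3S,4S,6R)-4-[(E)-2-chlorovinyl]-3-methoxy-1,3-dimethyl-7-oxabicyclo[4.1.0]heptane
Product: 20 (1R,2R,4S,5S)-2-chloro-5-[(E)-2-chlorovinyl]-4-methoxy-2,4-dimethylcyclohexan-1-ol
Conditions: HCl (1.0 M in Et2O, 1.1 equiv), CH2Cl2, −40 °C
Reagents that add atoms: hydrogen chloride, Cl
Why: Acid-mediated epoxide opening: chloride attacks the tertiary C1 of the protonated epoxide from the face opposite to oxygen (inversion, trans-diaxial Fürst–Plattner opening of the chair that keeps the C3 methyl and the C4 chlorovinyl equatorial), which sets C1 with axial chlorine and leaves the C6 hydroxyl trans to it.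

Step 15
Reactants: 20 (1R,2R,4S,5S)-2-chloro-5-[(E)-2-chlorovinyl]-4-methoxy-2,4-dimethylcyclohexan-1-ol
Product: 22 (1R,2S,4S,5S)-2-bromo-1-chloro-4-[(E)-2-chlorovinyl]-5-methoxy-1,5-dimethylcyclohexane, via triflate 21 (not isolated)
Conditions: Tf2O, pyridine, CH2Cl2, −30 °C; then Bu4NBr, −30 °C to 20 °C
Reagents that add atoms: tetrabutylammonium bromide, [Br-].CCCC[N+](CCCC)(CCCC)CCCC; trifluoromethanesulfonic anhydride, O=S(=O)(OS(=O)(=O)C(F)(F)F)C(F)(F)F (atoms kept only in 21)
Why: SN2 displacement of the secondary triflate by bromide inverts C6 and places bromine equatorial and cis to the C1 chlorine; the β-chlorine disfavours ionization of the triflate, and a triflate is chosen because C6 is flanked by the fully substituted C1.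

Step 16
Reactants: 22 (1R,2S,4S,5S)-2-bromo-1-chloro-4-[(E)-2-chlorovinyl]-5-methoxy-1,5-dimethylcyclohexane
Product: 23 (1R,2S,4S,5R)-1,4-dibromo-5-chloro-2-[(E)-2-chlorovinyl]-1,5-dimethylcyclohexane
Conditions: BBr3 (1.1 equiv), CH2Cl2, −78 °C; cold aq. NaHCO3 quench
Reagents that add atoms: boron tribromide, BrB(Br)Br
Why: BBr3 cleavage of a tertiary alkyl methyl ether by ionization of the C3–O bond; bromide is expected to enter C3 anti to the departing oxygen and from the equatorial side, because the axial side is blocked by the syn-axial C1–Cl, which would set C3 as R with bromine equatorial and trans to the chlorovinyl group.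

**Compound list**

1 | (S)-(+)-linalool, (S)-3,7-dimethylocta-1,6-dien-3-ol | CC(C)=CCC[C@@](O)(C)C=C | starting material
2 | (S)-3-methoxy-3,7-dimethylocta-1,6-diene | CC(C)=CCC[C@@](OC)(C)C=C | intermediate
3 | 3,3-dimethyl-5-[(3S)-3-methoxy-3-methylpent-4-en-1-yl]-1,2,4-trioxolane (ozonide, both C5 epimers) | CC1(C)OOC(CC[C@@](OC)(C)C=C)O1 | intermediate (not isolated)
4 | (S)-4-methoxy-4-methylhex-5-enal | O=CCC[C@@](OC)(C)C=C | intermediate
5 | methyl (S)-4-methoxy-4-methylhex-5-enoate | COC(=O)CC[C@@](OC)(C)C=C | intermediate
6 | allyltrimethylsilane | C=CC[Si](C)(C)C | starting material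
7 | methyl (S,E)-4-methoxy-4-methyl-7-(trimethylsilyl)hept-5-enoate | COC(=O)CC[C@@](OC)(C)/C=C/C[Si](C)(C)C | intermediate
8 | (S,E)-(4,7-dimethoxy-4-methylocta-2,7-dien-1-yl)trimethylsilane | C=C(OC)CC[C@@](OC)(C)/C=C/C[Si](C)(C)C | intermediate
9 | (3S,4S)-1,1,4-trimethoxy-4-methyl-3-vinylcyclohexane | COC1(OC)CC[C@@](OC)(C)[C@H](C=C)C1 | intermediate
10 | (E)-1,2-dichloroethene | Cl/C=C/Cl | starting material
11 | (3S,4S)-3-[(E)-2-chlorovinyl]-1,1,4-trimethoxy-4-methylcyclohexane | COC1(OC)CC[C@@](OC)(C)[C@H](/C=C/Cl)C1 | intermediate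
12 | (3S,4S)-3-[(E)-2-chlorovinyl]-4-methoxy-4-methylcyclohexan-1-one | O=C1CC[C@@](OC)(C)[C@H](/C=C/Cl)C1 | intermediate
13 | (4S,5S)-5-[(E)-2-chlorovinyl]-2-(hydroxymethylidene)-4-methoxy-4-methylcyclohexan-1-one | O=C1C(=CO)C[C@@](OC)(C)[C@H](/C=C/Cl)C1 | intermediate
14 | (4S,5S)-4-[(E)-2-chlorovinyl]-5-methoxy-1,5-dimethyl-2-oxocyclohexane-1-carbaldehyde (both C1 epimers) | O=CC1(C)C[C@@](OC)(C)[C@H](/C=C/Cl)CC1=O | intermediate (not isolated)
15 | (2S,4S,5S)-5-[(E)-2-chlorovinyl]-4-methoxy-2,4-dimethylcyclohexan-1-one | O=C1[C@@H](C)C[C@@](OC)(C)[C@H](/C=C/Cl)C1 | intermediate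
16 | (1R,2S,4S,5S)-5-[(E)-2-chlorovinyl]-4-methoxy-2,4-dimethylcyclohexan-1-ol | O[C@H]1[C@@H](C)C[C@@](OC)(C)[C@H](/C=C/Cl)C1 | intermediate
17 | (1R,2S,4S,5S)-5-[(E)-2-chlorovinyl]-4-methoxy-2,4-dimethylcyclohexyl phosphorodichloridate | O=P(Cl)(Cl)O[C@H]1[C@@H](C)C[C@@](OC)(C)[C@H](/C=C/Cl)C1 | intermediate (not isolated)
18 | (4S,5S)-4-[(E)-2-chlorovinyl]-5-methoxy-1,5-dimethylcyclohex-1-ene | C1=C(C)C[C@@](OC)(C)[C@H](/C=C/Cl)C1 | intermediate
19 | (1S,3S,4S,6R)-4-[(E)-2-chlorovinyl]-3-methoxy-1,3-dimethyl-7-oxabicyclo[4.1.0]heptane | C[C@]1(O2)C[C@@](OC)(C)[C@H](/C=C/Cl)C[C@H]12 | intermediate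
20 | (1R,2R,4S,5S)-2-chloro-5-[(E)-2-chlorovinyl]-4-methoxy-2,4-dimethylcyclohexan-1-ol | O[C@H]1[C@](C)(Cl)C[C@@](OC)(C)[C@H](/C=C/Cl)C1 | intermediate
21 | (1R,2R,4S,5S)-2-chloro-5-[(E)-2-chlorovinyl]-4-methoxy-2,4-dimethylcyclohexyl trifluoromethanesulfonate | O=S(=O)(O[C@H]1[C@](C)(Cl)C[C@@](OC)(C)[C@H](/C=C/Cl)C1)C(F)(F)F | intermediate (not isolated)
22 | (1R,2S,4S,5S)-2-bromo-1-chloro-4-[(E)-2-chlorovinyl]-5-methoxy-1,5-dimethylcyclohexane | Br[C@@H]1[C@](C)(Cl)C[C@@](OC)(C)[C@H](/C=C/Cl)C1 | intermediate
23 | (1R,2S,4S,5R)-1,4-dibromo-5-chloro-2-[(E)-2-chlorovinyl]-1,5-dimethylcyclohexane | C[C@@]1(Cl)C[C@@](C)(Br)[C@H](/C=C/Cl)C[C@@H]1Br | target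

**Step count and risks**

Total step count: 16. Longest linear sequence: 16 steps, from (S)-linalool 1 to 23.

The three steps most likely to fail:

1. Step 16, the C3 ether to bromide exchange. The tertiary C3 cation may be captured by bromide with poor facial selectivity or with return from the face of the departing oxygen. A 1,2-hydride shift from C4 would give an allylic cation, and the C1 chloride could exchange with bromide. The fallback sets out from 22 and comes back at 23, and replaces cation capture by radical capture. Loss of methanol with TMSOTf and 2,6-di-tert-butyl-4-methylpyridine in CH2Cl2 at −40 °C, the way tert-butyl ethers are cleaved to isobutene, should give (1R,2S,4S)-2-bromo-1-chloro-4-[(E)-2-chlorovinyl]-1-methyl-5-methylidenecyclohexane F1 together with its endocyclic isomer (3R,4S,6S)-4-bromo-3-chloro-6-[(E)-2-chlorovinyl]-1,3-dimethylcyclohex-1-ene F2. Both alkenes funnel into the same tertiary C3 radical under hydrogen-atom-transfer Markovnikov hydrobromination (Co(acac)2, t-BuOOH, Et3SiH, TsBr, n-PrOH, rt). A radical cannot undergo the hydride shift, and bromine should be delivered to the face not shielded by the axial C1–Cl, to give 23.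

2. Step 15, inversion at C6. Bromide must enter at a secondary carbon next to the fully substituted C1 and syn to its axial chlorine, so E2 loss of triflic acid toward C5 and chlorine participation (retention or halogen migration) may outrun direct displacement. The fallback sets out from alkene 18 and comes back at 22, and is the stoichiometric form of selenium-mediated syn-dihalogenation. Anti-chloroselenation with PhSeCl (CH2Cl2, −78 °C to 20 °C, thermodynamic Markovnikov adduct) should give [(1R,2R,4S,5S)-2-chloro-5-[(E)-2-chlorovinyl]-4-methoxy-2,4-dimethylcyclohexyl](phenyl)selane F3. Bromine then turns the selenide into a tetravalent selenium dibromide, whose C6–Se bond is displaced by bromide with inversion, to give 22 without the epoxide, the chlorohydrin or a sulfonate.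

3. Step 6, the anodic ring closure. Methanol may capture the radical cation before C4–C5 forms, since both enol ether carbons must end up in the ring and C4 sits next to the quaternary C3. The 4-alkoxy allylsilane may undergo acid-induced 1,4-elimination at the anode, and the chair preference may give low selectivity at C4. The fallback sets out from ester 5 and comes back at ketal 9, and closes C4–C5 with normal polarity by a Tsuji–Trost alkylation. Claisen condensation of 5 with the lithium enolate of methyl acetate (LDA, THF, −78 °C) gives methyl (S)-6-methoxy-6-methyl-3-oxooct-7-enoate F4. Cross-metathesis with allyl methyl carbonate (second-generation Hoveyda–Grubbs catalyst, CH2Cl2, 40 °C) gives methyl (S,E)-6-methoxy-9-[(methoxycarbonyl)oxy]-6-methyl-3-oxonon-7-enoate F5. Pd(PPh3)4 (zerovalent palladium) in THF ionizes the carbonate, and the β-keto ester carbon C5 attacks the C4 terminus of the π-allyl complex to close the six-membered ring as methyl (2R,3S)-3-methoxy-3-methyl-6-oxo-2-vinylcyclohexane-1-carboxylate F6. Krapcho demethoxycarbonylation (LiCl, wet DMSO, 130 °C) gives (3S,4S)-4-methoxy-4-methyl-3-vinylcyclohexan-1-one F7, where any C4 epimer is separated, and HC(OMe)3, MeOH and TsOH (cat.) return 9.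

**Further compounds**

F1 | step 16 | (1R,2S,4S)-2-bromo-1-chloro-4-[(E)-2-chlorovinyl]-1-methyl-5-methylidenecyclohexane | Br[C@@H]1[C@](C)(Cl)CC(=C)[C@H](/C=C/Cl)C1
F2 | step 16 | (3R,4S,6S)-4-bromo-3-chloro-6-[(E)-2-chlorovinyl]-1,3-dimethylcyclohex-1-ene | Br[C@@H]1[C@](C)(Cl)C=C(C)[C@H](/C=C/Cl)C1
F3 | step 15 | [(1R,2R,4S,5S)-2-chloro-5-[(E)-2-chlorovinyl]-4-methoxy-2,4-dimethylcyclohexyl](phenyl)selane | c1ccccc1[Se][C@H]1[C@](C)(Cl)C[C@@](OC)(C)[C@H](/C=C/Cl)C1
F4 | step 6 | methyl (S)-6-methoxy-6-methyl-3-oxooct-7-enoate | COC(=O)CC(=O)CC[C@@](OC)(C)C=C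
F5 | step 6 | methyl (S,E)-6-methoxy-9-[(methoxycarbonyl)oxy]-6-methyl-3-oxonon-7-enoate | COC(=O)CC(=O)CC[C@@](OC)(C)/C=C/COC(=O)OC
F6 | step 6 | methyl (2R,3S)-3-methoxy-3-methyl-6-oxo-2-vinylcyclohexane-1-carboxylate (C1 epimers and enol) | COC(=O)C1C(=O)CC[C@@](OC)(C)[C@@H]1C=C
F7 | step 6 | (3S,4S)-4-methoxy-4-methyl-3-vinylcyclohexan-1-one | O=C1CC[C@@](OC)(C)[C@H](C=C)C1
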